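**Plan**

1. Retrosynthesis: remove the acetate and silyl groups; cut C8–CH3 (enol triflate of a C8 ketone); cut C9–H and C9–C11 back to a C9 ketone plus a C11–C15 Grignard reagent; cut ring A across C1–C10 and C4–C5 as a [4+2] cycloaddition.
2. Enabling feature: ring A carries its two oxygens on adjacent C2 and C3, flanked by C1H2 and C4(CH3)2. It is therefore a masked C2=C3 enediol, the adduct of a 2,3-dioxy-1,3-diene (C1–C4) with the C5=C10 bond that ring A shares with ring B.
3. Forward: ring B is 2-methoxy-6-methyl-1,4-benzoquinone (its methyl is C20; its OMe is the latent C8 carbonyl and switches off the second C=C). Ring A is fused on by an enantioselective Diels–Alder reaction, and the side chain is then joined at the C9 carbonyl.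
4. Ring B is then edited: Stork–Danheiser transposition (C6 oxygen out, carbonyl to C8), reductive loss of the C9 hydroxyl, conjugate reduction to an enol triflate, and methyl cross-coupling (Δ7, C17). Ring A is unveiled last.
5. Stereochemistry: C10 from the chiral Lewis acid; C5 by protonation of the ring-fusion enolate opposite the axial C4 and C10 methyls; C9 by protonation of a samarium enolate opposite the C10 methyl; C3 by axial protonation of the C2 enol; 13E by syn-carboalumination.

Key step: step 4

Remark: ring and chain positions are numbered as in labdanes (C1–C10 decalin, C11–C16 side chain, C17 on C8, C18/C19 on C4, C20 on C10); "ent" marks the enantiomeric labdane series of the target.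
Remark: the catalyst antipode in step 4 is assumed to deliver the diene to the quinone face that gives the drawn configuration at the methyl-bearing ring-fusion carbon; if the sense of induction is the opposite, the mirror-image catalyst is used and nothing else changes.

**Step 1**
Reactants: 1 4-methylpentane-2,3-dione
Product: 2 2-(tert-butyldimethylsilyloxy)-4-methylpent-1-en-3-one
Conditions: LiN(i-Pr)2, THF, −78 °C; then t-BuMe2SiCl, HMPA, −78 → 0 °C
Reagents that add atoms: tert-butyldimethylsilyl chloride, CC(C)(C)[Si](C)(C)Cl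
Why: kinetic deprotonation should take the unhindered acetyl methyl and not the isopropyl methine, and O-silylation of the lithium enolate gives the silyl enol ether (kinetic enolate trapping).

**Step 2**
Reactants: 2 2-(tert-butyldimethylsilyloxy)-4-methylpent-1-en-3-one
Product: 3 2-(tert-butyldimethylsilyloxy)-4-methyl-3-(triisopropylsilyloxy)penta-1,3-diene
Conditions: i-Pr3SiOTf, Et3N, CH2Cl2, 0 °C → rt
Reagents that add atoms: triisopropylsilyl triflate, CC(C)[Si](C(C)C)(C(C)C)OS(=O)(=O)C(F)(F)F
Why: soft enolisation of the remaining ketone, whose only α-hydrogen is the isopropyl methine, should give the tetrasubstituted enol ether and so place the robust silyl group on O3 and the labile one on O2.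

**Step 3**
Reactants: 4 2-methoxy-6-methylphenol
Product: 5 2-methoxy-6-methyl-1,4-benzoquinone
Conditions: O2 (1 atm), Co(salen) [N,N'-ethylenebis(salicylideneiminato)cobalt, divalent cobalt] (5 mol %), DMF, rt
Reagents that add atoms: dioxygen, O=O
Why: cobalt–salen-catalysed aerobic para-oxidation of a 2,6-disubstituted phenol should give the p-quinone.

**Step 4**
Reactants: 5 2-methoxy-6-methyl-1,4-benzoquinone; 3 2-(tert-butyldimethylsilyloxy)-4-methyl-3-(triisopropylsilyloxy)penta-1,3-diene
Product: 6 (4aS,8aR)-7-(tert-butyldimethylsilyloxy)-2-methoxy-5,5,8a-trimethyl-6-(triisopropylsilyloxy)-4a,5,8,8a-tetrahydronaphthalene-1,4-dione (cis-fused; labdane locants: 6,9-dione; 8-OMe; 2-OTBS; 3-OTIPS)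
Conditions: chiral oxazaborolidinium triflimide [(S)-3,3-diphenyl-1-(2-methylphenyl)tetrahydro-1H,3H-pyrrolo[1,2-c][1,3,2]oxazaborole·HNTf2] (20 mol %), CH2Cl2, −78 → −40 °C
Reagents that add atoms: none
Why: Diels–Alder reaction of the electron-rich 2,3-bis(silyloxy)diene with the quinone, whose more basic vinylogous-ester carbonyl (C6=O) is bound by the cationic boron Lewis acid; the bond from the unhindered CH2 terminus (C1) to the methyl-bearing β-carbon (C10) should run ahead and the C(CH3)2 terminus (C4) then closes onto C5. The closest known reaction type is the chiral oxazaborolidinium-catalysed Diels–Alder reaction of benzoquinones with 2-silyloxydienes, which gives angular-methyl cis-decalindiones. Ring A is closed as a six-membered ring by suprafacial [4+2] addition across the cis C5=C10 bond, so the ring fusion is cis at this stage. The only lasting new stereocentre, quaternary C10, is set by the catalyst, which shields one face of the quinone C=C; C5 is formed too but is reset in step 8. Site selectivity is secured because the methoxy-bearing C=C is a deactivated vinylogous ester. Regiochemistry is secured because the other orientation would join the C(CH3)2 terminus to the methyl-bearing carbon and build two contiguous quaternary centres, and the polarisation by the C2 silyl enol ether points the same way.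

**Step 5**
Reactants: 7 4-bromobut-1-yne
Product: 9 ethyl (E)-5-bromo-3-methylpent-2-enoate, via alkenylalane 8 (not isolated)
Conditions: AlMe3, Cp2ZrCl2 (20 mol %), CH2Cl2, 0 °C → rt; then ClCO2Et, 0 °C
Reagents that add atoms: trimethylaluminium, C[Al](C)C; ethyl chloroformate, CCOC(=O)Cl
Why: zirconium-catalysed syn-carboalumination of the terminal alkyne (methyl to the internal carbon) fixes the E trisubstituted alkene, and the alkenylalane is acylated with retention.

**Step 6**
Reactants: 9 ethyl (E)-5-bromo-3-methylpent-2-enoate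
Product: 10 (E)-5-bromo-3-methylpent-2-en-1-ol
Conditions: i-Bu2AlH, CH2Cl2, −78 °C
Reagents that add atoms: none
Why: 1,2-reduction of the conjugated ester by the aluminium hydride should give the allylic alcohol and leave the primary bromide and the alkene geometry untouched.

**Step 7**
Reactants: 10 (E)-5-bromo-3-methylpent-2-en-1-ol
Product: 11 (E)-(5-bromo-3-methylpent-2-enyloxy)(tert-butyl)diphenylsilane
Conditions: t-BuPh2SiCl, imidazole, CH2Cl2, 0 °C → rt
Reagents that add atoms: tert-butyldiphenylsilyl chloride, CC(C)(C)[Si](Cl)(c1ccccc1)c1ccccc1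
Why: standard silylation of a primary alcohol; this silyl ether should survive the organometallic, hydride and dilute-acid steps that follow.

**Step 8**
Reactants: 6 cis-fused cycloadduct; 11 (E)-(5-bromo-3-methylpent-2-enyloxy)(tert-butyl)diphenylsilane
Product: 15 15-(tert-butyldiphenylsilyloxy)-2-(tert-butyldimethylsilyloxy)-9-hydroxy-8-methoxy-3-(triisopropylsilyloxy)-17-nor-ent-labda-2,7,13E-trien-6-one (H-5 trans and 9-OH cis to CH3-20), via potassium dienolate 12 (not isolated), via Grignard reagent 13 (not isolated), via dienolate alkoxide 14 (not isolated)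
Conditions: 11: Mg, THF, 40 °C; 6: KN(SiMe3)2, THF, −78 °C; combine in the presence of LaCl3·2LiCl (0.3 equiv), −78 → −30 °C; AcOH, −78 °C
Reagents that add atoms: none
Why: Grignard 1,2-addition to C9, the only carbonyl left once the vinylogous ester is masked as its C5 dienolate (which also blocks conjugate addition), followed by kinetic C-protonation of the ring-fusion enolate on the face opposite the two flanking axial methyls (on C4 and C10), should give the trans fusion; the C9 carbinol configuration (attack anti to CH3-20) does not matter because C9 is reset in step 10.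

**Step 9**
Reactants: 15 trans-fused C9 carbinol
Product: 17 15-(tert-butyldiphenylsilyloxy)-2-(tert-butyldimethylsilyloxy)-9-hydroxy-3-(triisopropylsilyloxy)-17-nor-ent-labda-2,6,13E-trien-8-one, via allylic alcohol 16 (not isolated)
Conditions: i-Bu2AlH, CH2Cl2, −78 °C; then 0.5 M aq. oxalic acid, THF, 0 °C
Reagents that add atoms: water, O
Why: Stork–Danheiser transposition, in which 1,2-reduction of the vinylogous-ester carbonyl and mild acid hydrolysis of the resulting γ-hydroxy enol ether move the carbonyl to C8 and delete the C6 oxygen without touching a stereocentre; this ionisation should be much faster than hydrolysis of the hindered tetrasubstituted ring A silyl enol ethers.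

**Step 10**
Reactants: 17 α-hydroxy enone
Product: 19 15-(tert-butyldiphenylsilyloxy)-2-(tert-butyldimethylsilyloxy)-3-(triisopropylsilyloxy)-17-nor-ent-labda-2,6,13E-trien-8-one (H-9 trans to CH3-20; side chain cis to it), via samarium dienolate 18 (not isolated)
Conditions: SmI2 (2.5 equiv), THF/MeOH, −78 °C
Reagents that add atoms: none
Why: SmI2 reductive cleavage of the α-hydroxy ketone C–O bond; methanol should protonate the samarium enolate at C9 from the face opposite the axial C10 methyl, which leaves the side chain equatorial and cis to that methyl.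

**Step 11**
Reactants: 19 C8 enone
Product: 21 15-(tert-butyldiphenylsilyloxy)-2-(tert-butyldimethylsilyloxy)-3-(triisopropylsilyloxy)-17-nor-ent-labda-2,7,13E-trien-8-yl triflate, via lithium enolate 20 (not isolated)
Conditions: LiBH(s-Bu)3, THF, −78 °C; then PhNTf2, −78 → 0 °C
Reagents that add atoms: N-phenylbis(trifluoromethanesulfonimide), O=S(=O)(N(c1ccccc1)S(=O)(=O)C(F)(F)F)C(F)(F)F
Why: conjugate hydride addition to the β-unsubstituted enone (the carbonyl is shielded by the substituted C9) should give the Δ7 enolate regiospecifically, and O-triflation traps it before C9 can be enolised.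

**Step 12**
Reactants: 21 enol triflate
Product: 22 15-(tert-butyldiphenylsilyloxy)-2-(tert-butyldimethylsilyloxy)-3-(triisopropylsilyloxy)-ent-labda-2,7,13E-triene
Conditions: MeMgBr, Fe(acac)3 (10 mol %), THF/NMP, −20 °C
Reagents that add atoms: methylmagnesium bromide, C[Mg]Br
Why: iron-catalysed cross-coupling (Kumada type) of the enol triflate with the methyl Grignard reagent should install C17 with the double bond held at C7–C8.

**Step 13**
Reactants: 22 fully silylated triene
Product: 25 ent-3β,15-dihydroxylabda-7,13E-dien-2-one, via silyloxy ketone 23 (not isolated), via hydroxy silyloxy ketone 24 (not isolated)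
Conditions: HF·pyridine, pyridine, THF, 0 °C → rt; then 48% aq. HF, MeCN, rt
Reagents that add atoms: none
Why: fluoride should first cleave the less hindered and more labile tert-butyldimethylsilyl enol ether on O2, and the C2 enol then ketonises by axial protonation at C3 (face opposite CH3-20) while O3 still carries the triisopropylsilyl group, which fixes the ketone at C2 and the C3 oxygen equatorial before the remaining silyl ethers are removed (fluoride desilylation).

**Step 14**
Reactants: 25 ent-3β,15-dihydroxylabda-7,13E-dien-2-one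
Product: 26 ent-3β-hydroxy-2-oxolabda-7,13E-dien-15-yl acetate [(E)-5-[(1R,4aS,6S,8aS)-6-hydroxy-2,5,5,8a-tetramethyl-7-oxo-1,4,4a,5,6,7,8,8a-octahydronaphthalen-1-yl]-3-methylpent-2-en-1-yl acetate]
Conditions: Ac2O (1.1 equiv), pyridine, CH2Cl2, 0 °C
Reagents that add atoms: acetic anhydride, CC(=O)OC(C)=O
Why: acylation should take the primary allylic alcohol and leave the neopentyl secondary α-ketol hydroxyl, which is flanked by the gem-dimethyl carbon and the ketone (chemoselective acetylation).

**Compound list**

1 | 4-methylpentane-2,3-dione | CC(=O)C(=O)C(C)C | starting material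
2 | 2-(tert-butyldimethylsilyloxy)-4-methylpent-1-en-3-one | C=C(O[Si](C)(C)C(C)(C)C)C(=O)C(C)C | intermediate
3 | 2-(tert-butyldimethylsilyloxy)-4-methyl-3-(triisopropylsilyloxy)penta-1,3-diene | C=C(O[Si](C)(C)C(C)(C)C)C(O[Si](C(C)C)(C(C)C)C(C)C)=C(C)C | intermediate
4 | 2-methoxy-6-methylphenol | COc1cccc(C)c1O | starting material
5 | 2-methoxy-6-methyl-1,4-benzoquinone | COC1=CC(=O)C=C(C)C1=O | intermediate
6 | (4aS,8aR)-7-(tert-butyldimethylsilyloxy)-2-methoxy-5,5,8a-trimethyl-6-(triisopropylsilyloxy)-4a,5,8,8a-tetrahydronaphthalene-1,4-dione (cis-fused cycloadduct) | O=C1C(OC)=CC(=O)[C@H]2C(C)(C)C(O[Si](C(C)C)(C(C)C)C(C)C)=C(O[Si](C)(C)C(C)(C)C)C[C@@]12C | intermediate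
7 | 4-bromobut-1-yne | C#CCCBr | starting material
8 | [(E)-4-bromo-2-methylbut-1-enyl]dimethylalane | C[Al](C)/C=C(\C)CCBr | intermediate (not isolated)
9 | ethyl (E)-5-bromo-3-methylpent-2-enoate | CCOC(=O)/C=C(\C)CCBr | intermediate
10 | (E)-5-bromo-3-methylpent-2-en-1-ol | OC/C=C(\C)CCBr | intermediate
11 | (E)-(5-bromo-3-methylpent-2-enyloxy)(tert-butyl)diphenylsilane | CC(C)(C)[Si](c1ccccc1)(c1ccccc1)OC/C=C(\C)CCBr | intermediate
12 | potassium C5(6)-dienolate of 6 | O=C1C(OC)=CC([O-])=C2C(C)(C)C(O[Si](C(C)C)(C(C)C)C(C)C)=C(O[Si](C)(C)C(C)(C)C)C[C@@]12C.[K+] | intermediate (not isolated)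
13 | [(E)-5-(tert-butyldiphenylsilyloxy)-3-methylpent-3-enyl]magnesium bromide | CC(C)(C)[Si](c1ccccc1)(c1ccccc1)OC/C=C(\C)CC[Mg]Br | intermediate (not isolated)
14 | C9 alkoxide C5(6)-dienolate formed by addition of 13 to 12 | CC(C)(C)[Si](c1ccccc1)(c1ccccc1)OC/C=C(\C)CC[C@@]1([O-])C(OC)=CC([O-])=C2C(C)(C)C(O[Si](C(C)C)(C(C)C)C(C)C)=C(O[Si](C)(C)C(C)(C)C)C[C@@]12C.[K+].[Mg+2].[Br-] | intermediate (not isolated)
15 | 15-(tert-butyldiphenylsilyloxy)-2-(tert-butyldimethylsilyloxy)-9-hydroxy-8-methoxy-3-(triisopropylsilyloxy)-17-nor-ent-labda-2,7,13E-trien-6-one (H-5 trans and 9-OH cis to CH3-20) | CC(C)(C)[Si](c1ccccc1)(c1ccccc1)OC/C=C(\C)CC[C@@]1(O)C(OC)=CC(=O)[C@@H]2C(C)(C)C(O[Si](C(C)C)(C(C)C)C(C)C)=C(O[Si](C)(C)C(C)(C)C)C[C@@]12C | intermediate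
16 | corresponding 6,9-diol (6-OH cis to CH3-20), 8-methoxy-7-ene | CC(C)(C)[Si](c1ccccc1)(c1ccccc1)OC/C=C(\C)CC[C@@]1(O)C(OC)=C[C@H](O)[C@@H]2C(C)(C)C(O[Si](C(C)C)(C(C)C)C(C)C)=C(O[Si](C)(C)C(C)(C)C)C[C@@]12C | intermediate (not isolated)
17 | 15-(tert-butyldiphenylsilyloxy)-2-(tert-butyldimethylsilyloxy)-9-hydroxy-3-(triisopropylsilyloxy)-17-nor-ent-labda-2,6,13E-trien-8-one | CC(C)(C)[Si](c1ccccc1)(c1ccccc1)OC/C=C(\C)CC[C@@]1(O)C(=O)C=C[C@@H]2C(C)(C)C(O[Si](C(C)C)(C(C)C)C(C)C)=C(O[Si](C)(C)C(C)(C)C)C[C@@]12C | intermediate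
18 | diiodosamarium C8(9)-dienolate (trivalent samarium) | CC(C)(C)[Si](c1ccccc1)(c1ccccc1)OC/C=C(\C)CCC1=C(O[Sm](I)I)C=C[C@@H]2C(C)(C)C(O[Si](C(C)C)(C(C)C)C(C)C)=C(O[Si](C)(C)C(C)(C)C)C[C@@]12C | intermediate (not isolated)
19 | 15-(tert-butyldiphenylsilyloxy)-2-(tert-butyldimethylsilyloxy)-3-(triisopropylsilyloxy)-17-nor-ent-labda-2,6,13E-trien-8-one (H-9 trans to CH3-20) | CC(C)(C)[Si](c1ccccc1)(c1ccccc1)OC/C=C(\C)CC[C@@H]1C(=O)C=C[C@@H]2C(C)(C)C(O[Si](C(C)C)(C(C)C)C(C)C)=C(O[Si](C)(C)C(C)(C)C)C[C@@]12C | intermediate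
20 | lithium C7(8)-enolate of the 6,7-dihydro ketone | CC(C)(C)[Si](c1ccccc1)(c1ccccc1)OC/C=C(\C)CC[C@@H]1C([O-])=CC[C@@H]2C(C)(C)C(O[Si](C(C)C)(C(C)C)C(C)C)=C(O[Si](C)(C)C(C)(C)C)C[C@@]12C.[Li+] | intermediate (not isolated)
21 | 15-(tert-butyldiphenylsilyloxy)-2-(tert-butyldimethylsilyloxy)-3-(triisopropylsilyloxy)-17-nor-ent-labda-2,7,13E-trien-8-yl triflate | CC(C)(C)[Si](c1ccccc1)(c1ccccc1)OC/C=C(\C)CC[C@@H]1C(OS(=O)(=O)C(F)(F)F)=CC[C@@H]2C(C)(C)C(O[Si](C(C)C)(C(C)C)C(C)C)=C(O[Si](C)(C)C(C)(C)C)C[C@@]12C | intermediate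
22 | 15-(tert-butyldiphenylsilyloxy)-2-(tert-butyldimethylsilyloxy)-3-(triisopropylsilyloxy)-ent-labda-2,7,13E-triene | CC(C)(C)[Si](c1ccccc1)(c1ccccc1)OC/C=C(\C)CC[C@@H]1C(C)=CC[C@@H]2C(C)(C)C(O[Si](C(C)C)(C(C)C)C(C)C)=C(O[Si](C)(C)C(C)(C)C)C[C@@]12C | intermediate
23 | 15-(tert-butyldiphenylsilyloxy)-ent-3β-(triisopropylsilyloxy)labda-7,13E-dien-2-one | CC(C)(C)[Si](c1ccccc1)(c1ccccc1)OC/C=C(\C)CC[C@@H]1C(C)=CC[C@@H]2C(C)(C)[C@H](O[Si](C(C)C)(C(C)C)C(C)C)C(=O)C[C@@]12C | intermediate (not isolated)
24 | 15-hydroxy-ent-3β-(triisopropylsilyloxy)labda-7,13E-dien-2-one | OC/C=C(\C)CC[C@@H]1C(C)=CC[C@@H]2C(C)(C)[C@H](O[Si](C(C)C)(C(C)C)C(C)C)C(=O)C[C@@]12C | intermediate (not isolated)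
25 | ent-3β,15-dihydroxylabda-7,13E-dien-2-one | OC/C=C(\C)CC[C@@H]1C(C)=CC[C@@H]2C(C)(C)[C@H](O)C(=O)C[C@@]12C | intermediate
26 | ent-3β-hydroxy-2-oxolabda-7,13E-dien-15-yl acetate; (3S,5S,9R,10S) | CC(=O)OC/C=C(\C)CC[C@@H]1C(C)=CC[C@@H]2C(C)(C)[C@H](O)C(=O)C[C@@]12C | target

**Step count**

Total: 14 steps. Longest linear sequence: 10 steps (steps 1, 2, 4, 8–14; the side-chain branch, steps 5–7 then 8–14, is equally long).

**Steps most likely to fail**

Step 4. The cycloaddition may stall after the first C–C bond (C1–C10), or the diene may be lost to silyl transfer or electron transfer to the quinone before ring closure. The fallback runs the ring construction as two separate conjugate additions. Setting out from 5 and 3, a Mukaiyama–Michael addition under the same chiral catalyst at −78 °C, with silyl transfer from O2 of the diene to the quinone oxygen, is stopped at the open silyl dienol ether F1. F1 is then closed by an intramolecular Mukaiyama–Michael reaction (Me3SiNTf2, 5 mol %, CH2Cl2, −78 °C): the C5 silyl dienol ether adds to the β,β-dimethyl enone carbon C4 and the silyl group returns to O2. This comes back to the route at 6; C5 may be a mixture, which step 8 resets.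

Step 8. Deprotonation of the very hindered C5–H may be incomplete, so that the Grignard reagent attacks or deprotonates the vinylogous ester, and protonation of the ring-fusion enolate may show poor facial selectivity. The fallback separates masking, addition and protonation and makes the protonation reagent-controlled. Setting out from 6, KN(SiMe3)2 then Me3SiCl (THF, −78 °C) gives the isolated trimethylsilyl dienol ether F2. Grignard reagent 13 with LaCl3·2LiCl adds to the C9 ketone of F2 to give the carbinol silyl dienol ether F3. F3 is C-protonated at −78 °C with the hindered Lewis-acid-assisted Brønsted acid made from SnCl4 and 2,2'-dihydroxy-1,1'-binaphthyl, a known reagent class for face-selective protonation of silyl enol ethers; either antipode can be tried. This comes back to the route at 15.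

Step 11. 1,2-Reduction of the C8 carbonyl may compete with conjugate hydride delivery, or proton transfer may scramble the enolate before O-triflation. Setting out from 19, RhCl(PPh3)3-catalysed 1,4-hydrosilylation with PhMe2SiH (benzene, rt) should give the dimethylphenylsilyl enol ether F4 regiospecifically. MeLi in THF cleaves this unhindered silyl enol ether, leaving the hindered ring A silyl ethers, and gives lithium enolate 20. Triflation with PhNTf2 as in step 11 comes back to the route at 21.

**Further compounds**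

F1 | step 4 | (6-position quaternary) 4-(tert-butyldimethylsilyloxy)-2-methoxy-6-methyl-6-[4-methyl-2-oxo-3-(triisopropylsilyloxy)pent-3-enyl]cyclohexa-2,4-dienone | O=C1C(OC)=CC(O[Si](C)(C)C(C)(C)C)=C[C@@]1(C)CC(=O)C(O[Si](C(C)C)(C(C)C)C(C)C)=C(C)C
F2 | step 8 | trimethylsilyl C5(6)-dienol ether of 6 | O=C1C(OC)=CC(O[Si](C)(C)C)=C2C(C)(C)C(O[Si](C(C)C)(C(C)C)C(C)C)=C(O[Si](C)(C)C(C)(C)C)C[C@@]12C
F3 | step 8 | C9 carbinol of F2 carrying the side chain (trimethylsilyl dienol ether of 15) | CC(C)(C)[Si](c1ccccc1)(c1ccccc1)OC/C=C(\C)CC[C@@]1(O)C(OC)=CC(O[Si](C)(C)C)=C2C(C)(C)C(O[Si](C(C)C)(C(C)C)C(C)C)=C(O[Si](C)(C)C(C)(C)C)C[C@@]12C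
F4 | step 11 | dimethylphenylsilyl C7(8)-enol ether of the 6,7-dihydro ketone derived from 19 | CC(C)(C)[Si](c1ccccc1)(c1ccccc1)OC/C=C(\C)CC[C@@H]1C(O[Si](C)(C)c3ccccc3)=CC[C@@H]2C(C)(C)C(O[Si](C(C)C)(C(C)C)C(C)C)=C(O[Si](C)(C)C(C)(C)C)C[C@@]12C
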